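# Proposed synthesis of CNP0122132.1 by acyl-transfer ring expansion of an O8-anchored seven-membered lactone

## Analysis of the target

The target is a furanoheliangolide. Its ten-membered carbocycle C1–C10 is bridged by O10 between C10 and C3, so that C10–C1(=O)–C2=C3–O10 is a 2,2-disubstituted 3(2H)-furanone and O10–C3–C4=C5–C6–C7–C8–C9–C10 is a nine-membered oxacycle (together an 11-oxabicyclo[6.2.1]undecane). A trans-fused α-methylene-γ-butyrolactone (O6–C12(=O)–C11(=C13H2)–C7) sits on C6–C7, C8 carries an angelate, and the (Z)-configured C4=C5 bond carries the acetoxymethyl carbon C15. The stereocentres C6 (R), C7 (R) and C8 (S) are contiguous, with O6, C11 and O8 on the same side of the extended C5–C9 chain; the quaternary C10 (R) is separated from them by C9H2. Sensitive groups are the exocyclic methylene lactone (Michael acceptor), the angelate (Z to E isomerisation), the Baylis–Hillman-type allylic acetate at C15, and the 6,12-lactone next to an 8-oxygen (translactonisation under base). The difficulty is the medium ring: C1–C5 are all sp2 and the furanone bridge adds strain, so closing it by a C–C bond late in the route fights both strain and entropy. The feature this route uses is that the furanone is the dehydrated form of a C1/C3 1,3-diketone plus the C10 hydroxyl, and that O8 lies five atoms from C3 (through C4=C5–C6–C7–C8) and five atoms from C2 (through C1–C10–C9–C8). A C3 acyl group parked on O8 as a seven-membered lactone (ring A) can therefore be handed to C2 through a seven-membered transition state, which turns ring A into the ten-membered ring.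

## Retrosynthetic reasoning

The exocyclic methylene of 25 is unmasked last from sulfide 23 (through sulfoxide 24), and the angelate of 23 is put on the free C8 hydroxyl of 20. Both esters and the Michael acceptor thus appear only after all base chemistry is over.

The key cut removes the C2–C3 bond and the O10–C3 bond of 20 and re-attaches C3 to O8. This gives bis-lactone 17, in which ring A (O8–C3(=O)–C4=C5–C6–C7–C8) is fused to the γ-lactone at C6–C7 and C8 carries the side chain C9–C10(OSi)(C14)–C1(=O)–C2H3. The cut is made here because the hard ten-membered ring is then replaced by an easy seven-membered lactone, and the forward reaction needs only a ketone enolate to add to a lactone carbonyl seven atoms away (via 18 and 19). The same step frees O8 for the angelate.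

Ring A of 17 is opened at C4=C5, which leads to acrylate ester 16. The seven-membered ring-closing metathesis is a routine ring size, and the ring itself enforces the Z geometry that is hard to secure on an open chain. Ester 16 comes from alcohol 14 and acid 15, and 15 comes from 9.

Sulfide 14 is the masked form of methylene lactone 13. Lactone 13 is cut at C7–C8 into aldehyde 6 and butenolide bromide 12. One Barbier step then forms the bond, regenerates the methylene lactone, and sets C7 and C8 from the single stereocentre C6 of 12.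

Bromide 12 is cut at its ring alkene to triene ester 11, which comes from dienol 8 and acid 9 (through 10). Dienol 8 is obtained from racemic 7 by kinetic resolution; its two different alkenes serve the two metatheses in turn.

Aldehyde 6 is traced through 5 to aldol adduct 4, cut at C9–C10 into silyl ketene thioacetal 2 and diketone 3. This one catalytic step sets C10 and delivers C8, C9, C10, C14, C1 and C2 in the right oxidation states. Thioacetal 2 comes from thioester 1.

## Alternatives that were turned down

Alternative 1: the textbook cut, C6–C7 together with the lactone C–O bond. Bromo-enal A1, with the furanone already in place, would be closed by an intramolecular Barbier or Nozaki–Hiyama allylation followed by lactonisation. It was turned down for four reasons: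
- The C–C bond is formed inside the strained nine-membered oxacycle that already contains the planar C1–C5 array, in competition with oligomerisation.
- The trans lactone needs the anti adduct, whereas the acyclic (Z)-bromide of A1 is a Z-type crotyl reagent whose chair transition state favours syn. C6/C7 control is therefore left to medium-ring conformations.
- The (Z)-enal of A1 is part of a push–pull dienone and can isomerise to the E form, which cannot cyclise.
- The step count is no lower.

Alternative 2: cut at C4=C5. Tetraene A2 would be closed by ring-closing metathesis. It was turned down because a trisubstituted alkene must form in the bridged nine-membered ring from a 1,1-disubstituted alkene of an electron-poor diene and a vinyl group flanked by the lactone oxygen. The step sets no stereocentre, so the whole stereotriad and C10 must be built on an open chain and the furanone made beforehand by a separate intermolecular sequence. The key step would form one bond and nothing else.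

Alternative 3: ring expansion of a dihydropyran. Diazoketone A3 would give, by metal carbenoid formation, oxonium ylide formation at the ring oxygen and [2,3]-sigmatropic shift, the bridged ten-membered ring A4 with C10 set by chirality transfer from C3. It was turned down for four reasons:
- The shift necessarily places the new alkene at C7=C8. C7 is erased, and the C7–C11 and C8–O bonds (two of the three contiguous stereocentres) must then be installed on a medium ring next to a doubly allylic C6–O.
- The tertiary carbenoid carries β-hydrogens and can undergo 1,2-hydride shift.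
- The endocyclic allyl unit C3–C4=C5 offers a competing shift.
- C2=C3 must still be dehydrogenated, so the gain of the key step is spent in the tail.

Key step: step 13

Remark: atoms are numbered as in germacranolides (C1 ketone, C3 enol-ether carbon, C4 bearing C15, C10 bearing C14, C11–C13 the lactone carbons; O6, O8, O10 the oxygens on those carbons). Compounds 14–24 are carried as mixtures of C11 epimers (24 also of sulfur epimers), because C11 becomes sp2 again in step 15. The (R,R)-configured bis(oxazoline) ligand is assumed to induce the sense opposite to its antipode.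

## Route

Step 1
Reactants: 1 S-ethyl ethanethioate
Product: 2 1-(ethylsulfanyl)-1-(trimethylsilyloxy)ethene
Conditions: LiN(iPr)2, THF, −78 °C; then Me3SiCl, −78 °C → rt
Reagents that add atoms: chlorotrimethylsilane, C[Si](C)(C)Cl
Why: Kinetic deprotonation of the thioester and O-silylation of the lithium enolate give the silyl ketene thioacetal, the standard nucleophile for Mukaiyama aldol additions.

Step 2
Reactants: 2 1-(ethylsulfanyl)-1-(trimethylsilyloxy)ethene, 3 butane-2,3-dione
Product: 4 S-ethyl (3R)-3-hydroxy-3-methyl-4-oxopentanethioate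
Conditions: Cu(OTf)2 (10 mol %), 2,2'-(propane-2,2-diyl)bis[(4R)-4-tert-butyl-4,5-dihydrooxazole], 3 (3 equiv), THF, −78 °C; then 1 M HCl
Reagents that add atoms: none
Why: Mukaiyama aldol addition to the 1,2-diketone held as a chelate on the C2-symmetric copper bis(oxazoline) Lewis acid; the ligand shields one carbonyl face and should set C10 (R), and the symmetric diketone, used in excess, raises no regiochemical question.

Step 3
Reactants: 4 S-ethyl (3R)-3-hydroxy-3-methyl-4-oxopentanethioate
Product: 5 S-ethyl (3R)-3-{[tert-butyl(dimethyl)silyl]oxy}-3-methyl-4-oxopentanethioate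
Conditions: TBSOTf, 2,6-lutidine, CH2Cl2, −78 → 0 °C
Reagents that add atoms: tert-butyldimethylsilyl trifluoromethanesulfonate, CC(C)(C)[Si](C)(C)OS(=O)(=O)C(F)(F)F
Why: The silyl triflate with a hindered base silylates the tertiary alcohol; the group keeps O10 from acting as an acyl-scrambling alkoxide in step 13, where it is removed.

Step 4
Reactants: 5 S-ethyl (3R)-3-{[tert-butyl(dimethyl)silyl]oxy}-3-methyl-4-oxopentanethioate
Product: 6 (3R)-3-{[tert-butyl(dimethyl)silyl]oxy}-3-methyl-4-oxopentanal
Conditions: Et3SiH, Pd/C (10 wt %), acetone, rt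
Reagents that add atoms: none
Why: Fukuyama reduction; palladium-catalysed hydrosilane reduction of the thioester stops at the aldehyde and leaves the ketone and the silyl ether untouched.

Step 5
Reactants: 7 rac-(4E)-hexa-1,4-dien-3-ol
Product: 8 (3S,4E)-hexa-1,4-dien-3-ol
Conditions: Ti(OiPr)4 (0.1 equiv), D-(−)-diisopropyl tartrate (0.15 equiv), t-BuOOH (0.6 equiv), 4 Å molecular sieves, CH2Cl2, −20 °C
Reagents that add atoms: none
Why: Sharpless kinetic resolution; with the D-(−)-tartrate the (R)-enantiomer is epoxidised quickly at its (E)-propenyl group, while the (S)-enantiomer is mismatched for that alkene and should be recovered.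

Step 6
Reactants: 8 (3S,4E)-hexa-1,4-dien-3-ol, 9 2-(bromomethyl)prop-2-enoic acid
Product: 11 (3S,4E)-hexa-1,4-dien-3-yl 2-(bromomethyl)prop-2-enoate, via acid chloride 10 (not isolated)
Conditions: 9, (COCl)2, DMF (cat.), CH2Cl2, 0 °C → rt; then 8, 2,6-lutidine, CH2Cl2, −20 °C
Reagents that add atoms: none
Why: Acylation of the secondary alcohol by the acid chloride with a hindered, weakly nucleophilic base, which avoids SN2′ attack on the allylic bromide; the stereocentre is not involved.

Step 7
Reactants: 11 (3S,4E)-hexa-1,4-dien-3-yl 2-(bromomethyl)prop-2-enoate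
Product: 12 (5R)-3-(bromomethyl)-5-[(1E)-prop-1-en-1-yl]furan-2(5H)-one
Conditions: second-generation Hoveyda–Grubbs catalyst (5 mol %), CH2Cl2 (0.01 M), 40 °C
Reagents that add atoms: none
Why: Ring-closing metathesis; the phosphine-free catalyst should load at the terminal vinyl group and close onto the 1,1-disubstituted acrylate to give the butenolide, leaving the slower internal propenyl group for step 12; C6 is untouched.

Step 8
Reactants: 6 (3R)-3-{[tert-butyl(dimethyl)silyl]oxy}-3-methyl-4-oxopentanal, 12 (5R)-3-(bromomethyl)-5-[(1E)-prop-1-en-1-yl]furan-2(5H)-one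
Product: 13 (4R,5R)-4-[(1S,3R)-3-{[tert-butyl(dimethyl)silyl]oxy}-1-hydroxy-3-methyl-4-oxopentyl]-3-methylidene-5-[(1E)-prop-1-en-1-yl]oxolan-2-one
Conditions: Zn dust, THF/saturated aqueous NH4Cl, 0 °C → rt
Reagents that add atoms: none
Why: Barbier allylation; the allylzinc reagent should react through its γ-carbon C7 with the aldehyde rather than the ketone and regenerate the exocyclic methylene. Attack anti to the C6 propenyl group gives the trans lactone (C7), and the butenolide ring holds the γ-substituent in the E-type position of a Zimmerman–Traxler chair, which leads to the anti adduct (C8 S).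

Step 9
Reactants: 13 (4R,5R)-4-[(1S,3R)-3-{[tert-butyl(dimethyl)silyl]oxy}-1-hydroxy-3-methyl-4-oxopentyl]-3-methylidene-5-[(1E)-prop-1-en-1-yl]oxolan-2-one
Product: 14 (4R,5R)-4-[(1S,3R)-3-{[tert-butyl(dimethyl)silyl]oxy}-1-hydroxy-3-methyl-4-oxopentyl]-3-[(phenylsulfanyl)methyl]-5-[(1E)-prop-1-en-1-yl]oxolan-2-one (C3 epimers)
Conditions: PhSH (1.1 equiv), Et3N (0.1 equiv), CH2Cl2, 0 °C
Reagents that add atoms: thiophenol, Sc1ccccc1
Why: Thia-Michael addition to the exocyclic methylene lactone, the only strong acceptor present; the sulfide masks it against the enolate of step 13, and the new C11 centre is removed again in step 15.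

Step 10
Reactants: 9 2-(bromomethyl)prop-2-enoic acid
Product: 15 2-[(acetyloxy)methyl]prop-2-enoic acid
Conditions: KOAc (3 equiv), AcOH, 60 °C
Reagents that add atoms: potassium acetate, CC(=O)[O-].[K+]
Why: Substitution of the activated allylic bromide by acetate (SN2 and SN2′ give the same product) in acetic acid, where the carboxylic acid stays protonated and does not compete.

Step 11
Reactants: 14 (4R,5R)-4-[(1S,3R)-3-{[tert-butyl(dimethyl)silyl]oxy}-1-hydroxy-3-methyl-4-oxopentyl]-3-[(phenylsulfanyl)methyl]-5-[(1E)-prop-1-en-1-yl]oxolan-2-one, 15 2-[(acetyloxy)methyl]prop-2-enoic acid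
Product: 16 (1S,3R)-3-{[tert-butyl(dimethyl)silyl]oxy}-3-methyl-4-oxo-1-{(2R,3R)-5-oxo-4-[(phenylsulfanyl)methyl]-2-[(1E)-prop-1-en-1-yl]oxolan-3-yl}pentyl 2-[(acetyloxy)methyl]prop-2-enoate
Conditions: DCC, DMAP (0.2 equiv), CH2Cl2, 0 °C → rt
Reagents that add atoms: none
Why: Steglich esterification of the C8 hydroxyl (which reacts from the open form of its hemiketal with the C1 ketone) parks the future C3 acyl group on O8; reversible attack of DMAP on the acetoxymethyl acrylate is degenerate and harmless.

Step 12
Reactants: 16 (1S,3R)-3-{[tert-butyl(dimethyl)silyl]oxy}-3-methyl-4-oxo-1-{(2R,3R)-5-oxo-4-[(phenylsulfanyl)methyl]-2-[(1E)-prop-1-en-1-yl]oxolan-3-yl}pentyl 2-[(acetyloxy)methyl]prop-2-enoate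
Product: 17 (4Z,6R,7R,8S,10R)-15-acetoxy-10-{[tert-butyl(dimethyl)silyl]oxy}-1-oxo-13-(phenylsulfanyl)-2,3-secogermacr-4-ene-3,8:12,6-diolide (ring A lactone O8–C3 fused to the γ-lactone O6–C12)
Conditions: second-generation Hoveyda–Grubbs catalyst (10 mol %), toluene (0.002 M), 80 °C
Reagents that add atoms: none
Why: Ring-closing metathesis to a seven-membered α,β-unsaturated lactone, a well-precedented ring size; the catalyst should enter at the propenyl group and close onto the acrylate, and the ring forces the new C4=C5 bond to be Z.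

Step 13
Reactants: 17 (4Z,6R,7R,8S,10R)-15-acetoxy-10-{[tert-butyl(dimethyl)silyl]oxy}-1-oxo-13-(phenylsulfanyl)-2,3-secogermacr-4-ene-3,8:12,6-diolide
Product: 20 (4Z,6R,7R,8S,10R)-15-acetoxy-3,10-epoxy-8-hydroxy-1-oxo-13-(phenylsulfanyl)germacra-2,4-dien-12,6-olide, via bridged hemiketal alkoxide 18 (not isolated), via ten-membered diketone 19 (not isolated)
Conditions: LiN(SiMe3)2 (1.1 equiv), THF (0.005 M), −78 → −20 °C; AcOH; then 48% aqueous HF, MeCN, 0 °C → rt
Reagents that add atoms: none
Why: Proposed new method: LiN(SiMe3)2 deprotonates the C2 methyl group, the only accessible ketone α-position (C10 is quaternary, the lactone and acetate α-hydrogens are several pKa units less acidic), and the enolate adds to the C3 lactone carbonyl, which is held close because the acyl carbon and the side chain both hang from C8/O8 (7-exo-trig addition giving bridged hemiketal alkoxide 18). Collapse of 18 with loss of the O8 alkoxide instead of the enolate carbon breaks the C3–O8 bond, so ring A is exchanged for the ten-membered carbocycle (a net three-atom ring expansion); proton transfer from C2 of diketone 19 to that alkoxide gives the diketonate, a gain of roughly fifteen pKa units that should outweigh the medium-ring strain and make the step irreversible. The closest known reaction types are the Baker–Venkataraman O-to-C acyl transfer, the Claisen acylation of ketone enolates by lactones, and ring enlargements by transacylation through cyclic tetrahedral intermediates. Aqueous HF then cleaves the tertiary silyl ether, and O10 closes onto the C3 carbonyl (5-exo-trig hemiketalisation) and loses water to give the 3(2H)-furanone, the thermodynamic sink among the possible hemiketals. No stereocentre is created: C6, C7, C8 and C10 are carried through unchanged, and the Z geometry of C4=C5, fixed by ring A, is kept because the alkene is not touched. The step needs attack at C3 and not at the γ-lactone carbonyl C12 (seven- against eight-membered transition state), no Michael addition (the methylene is masked as the sulfide), and no lasting alkoxide that could translactonise between O6 and O8 (about one equivalent of base, and the alkoxide is quenched internally by the diketone).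

Step 14
Reactants: 20 (4Z,6R,7R,8S,10R)-15-acetoxy-3,10-epoxy-8-hydroxy-1-oxo-13-(phenylsulfanyl)germacra-2,4-dien-12,6-olide, 21 (2Z)-2-methylbut-2-enoic acid (angelic acid)
Product: 23 (4Z,6R,7R,8S,10R)-15-acetoxy-8-{[(2Z)-2-methylbut-2-enoyl]oxy}-3,10-epoxy-1-oxo-13-(phenylsulfanyl)germacra-2,4-dien-12,6-olide, via mixed anhydride 22 (not isolated)
Conditions: 21, 2,4,6-trichlorobenzoyl chloride, Et3N, toluene, rt; then 20, toluene, 80 °C
Reagents that add atoms: none
Why: Yamaguchi-type mixed-anhydride esterification run without DMAP, the usual way to make angelates without Z to E isomerisation; O8 is the only free hydroxyl.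

Step 15
Reactants: 23 (4Z,6R,7R,8S,10R)-15-acetoxy-8-{[(2Z)-2-methylbut-2-enoyl]oxy}-3,10-epoxy-1-oxo-13-(phenylsulfanyl)germacra-2,4-dien-12,6-olide
Product: 25 (4Z,6R,7R,8S,10R)-15-acetoxy-8-{[(2Z)-2-methylbut-2-enoyl]oxy}-3,10-epoxy-1-oxogermacra-2,4,11(13)-trien-12,6-olide (CNP0122132.1), via sulfoxide 24 (not isolated)
Conditions: mCPBA (1.0 equiv), CH2Cl2, −78 °C; then NaHCO3, toluene, 90 °C
Reagents that add atoms: none
Why: Chemoselective S-oxidation at low temperature (all alkenes are electron-poor) followed by thermal syn elimination of the β-sulfinyl lactone (sulfoxide elimination), whose only β-hydrogen is H11, should restore the C11=C13 methylene under neutral conditions.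

## Compound list

1 | S-ethyl ethanethioate | CC(=O)SCC | starting material
2 | 1-(ethylsulfanyl)-1-(trimethylsilyloxy)ethene | C=C(O[Si](C)(C)C)SCC | intermediate
3 | butane-2,3-dione | CC(=O)C(C)=O | starting material
4 | S-ethyl (3R)-3-hydroxy-3-methyl-4-oxopentanethioate | CCSC(=O)C[C@@](C)(O)C(C)=O | intermediate
5 | S-ethyl (3R)-3-{[tert-butyl(dimethyl)silyl]oxy}-3-methyl-4-oxopentanethioate | CCSC(=O)C[C@@](C)(O[Si](C)(C)C(C)(C)C)C(C)=O | intermediate
6 | (3R)-3-{[tert-butyl(dimethyl)silyl]oxy}-3-methyl-4-oxopentanal | O=CC[C@@](C)(O[Si](C)(C)C(C)(C)C)C(C)=O | intermediate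
7 | rac-(4E)-hexa-1,4-dien-3-ol | C=CC(O)/C=C/C | starting material
8 | (3S,4E)-hexa-1,4-dien-3-ol | C=C[C@H](O)/C=C/C | intermediate
9 | 2-(bromomethyl)prop-2-enoic acid | C=C(CBr)C(=O)O | starting material
10 | 2-(bromomethyl)prop-2-enoyl chloride | C=C(CBr)C(Cl)=O | intermediate (not isolated)
11 | (3S,4E)-hexa-1,4-dien-3-yl 2-(bromomethyl)prop-2-enoate | C=C(CBr)C(=O)O[C@@H](C=C)/C=C/C | intermediate
12 | (5R)-3-(bromomethyl)-5-[(1E)-prop-1-en-1-yl]furan-2(5H)-one | O=C1O[C@H](/C=C/C)C=C1CBr | intermediate
13 | (4R,5R)-4-[(1S,3R)-3-{[tert-butyl(dimethyl)silyl]oxy}-1-hydroxy-3-methyl-4-oxopentyl]-3-methylidene-5-[(1E)-prop-1-en-1-yl]oxolan-2-one | C=C1C(=O)O[C@H](/C=C/C)[C@H]1[C@@H](O)C[C@@](C)(O[Si](C)(C)C(C)(C)C)C(C)=O | intermediate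
14 | (4R,5R)-4-[(1S,3R)-3-{[tert-butyl(dimethyl)silyl]oxy}-1-hydroxy-3-methyl-4-oxopentyl]-3-[(phenylsulfanyl)methyl]-5-[(1E)-prop-1-en-1-yl]oxolan-2-one (C3 epimers) | C(Sc1ccccc1)C1C(=O)O[C@H](/C=C/C)[C@H]1[C@@H](O)C[C@@](C)(O[Si](C)(C)C(C)(C)C)C(C)=O | intermediate
15 | 2-[(acetyloxy)methyl]prop-2-enoic acid | C=C(COC(C)=O)C(=O)O | intermediate
16 | (1S,3R)-3-{[tert-butyl(dimethyl)silyl]oxy}-3-methyl-4-oxo-1-{(2R,3R)-5-oxo-4-[(phenylsulfanyl)methyl]-2-[(1E)-prop-1-en-1-yl]oxolan-3-yl}pentyl 2-[(acetyloxy)methyl]prop-2-enoate | C(Sc1ccccc1)C1C(=O)O[C@H](/C=C/C)[C@H]1[C@@H](OC(=O)C(=C)COC(C)=O)C[C@@](C)(O[Si](C)(C)C(C)(C)C)C(C)=O | intermediate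
17 | (4Z,6R,7R,8S,10R)-15-acetoxy-10-{[tert-butyl(dimethyl)silyl]oxy}-1-oxo-13-(phenylsulfanyl)-2,3-secogermacr-4-ene-3,8:12,6-diolide | CC(=O)OCC1=C[C@H]2OC(=O)C(CSc3ccccc3)[C@@H]2[C@@H](OC1=O)C[C@@](C)(O[Si](C)(C)C(C)(C)C)C(C)=O | intermediate
18 | lithium alkoxide of (4Z,6R,7R,8S,10R)-15-acetoxy-10-{[tert-butyl(dimethyl)silyl]oxy}-3,8-epoxy-3-hydroxy-1-oxo-13-(phenylsulfanyl)germacr-4-en-12,6-olide (SMILES drawn as the neutral hemiketal) | CC(=O)OCC1=C[C@H]2OC(=O)C(CSc3ccccc3)[C@@H]2[C@@H]2C[C@@](C)(O[Si](C)(C)C(C)(C)C)C(=O)CC1(O)O2 | intermediate (not isolated)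
19 | (4Z,6R,7R,8S,10R)-15-acetoxy-10-{[tert-butyl(dimethyl)silyl]oxy}-8-hydroxy-1,3-dioxo-13-(phenylsulfanyl)germacr-4-en-12,6-olide (formed as its lithium enolate) | CC(=O)OC/C1=C/[C@H]2OC(=O)C(CSc3ccccc3)[C@@H]2[C@@H](O)C[C@@](C)(O[Si](C)(C)C(C)(C)C)C(=O)CC1=O | intermediate (not isolated)
20 | (4Z,6R,7R,8S,10R)-15-acetoxy-3,10-epoxy-8-hydroxy-1-oxo-13-(phenylsulfanyl)germacra-2,4-dien-12,6-olide | C(Sc4ccccc4)C1C(=O)O[C@@H]2/C=C(/COC(C)=O)C3=CC(=O)[C@@](C)(C[C@H](O)[C@@H]12)O3 | intermediate
21 | (2Z)-2-methylbut-2-enoic acid (angelic acid) | C/C=C(/C)C(=O)O | starting material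
22 | (2Z)-2-methylbut-2-enoic 2,4,6-trichlorobenzoic anhydride | C/C=C(/C)C(=O)OC(=O)c1c(Cl)cc(Cl)cc1Cl | intermediate (not isolated)
23 | (4Z,6R,7R,8S,10R)-15-acetoxy-8-{[(2Z)-2-methylbut-2-enoyl]oxy}-3,10-epoxy-1-oxo-13-(phenylsulfanyl)germacra-2,4-dien-12,6-olide | C(Sc4ccccc4)C1C(=O)O[C@@H]2/C=C(/COC(C)=O)C3=CC(=O)[C@@](C)(C[C@H](OC(=O)/C(C)=C\C)[C@@H]12)O3 | intermediate
24 | (4Z,6R,7R,8S,10R)-15-acetoxy-8-{[(2Z)-2-methylbut-2-enoyl]oxy}-3,10-epoxy-1-oxo-13-(phenylsulfinyl)germacra-2,4-dien-12,6-olide | C(S(=O)c4ccccc4)C1C(=O)O[C@@H]2/C=C(/COC(C)=O)C3=CC(=O)[C@@](C)(C[C@H](OC(=O)/C(C)=C\C)[C@@H]12)O3 | intermediate (not isolated)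
25 | (4Z,6R,7R,8S,10R)-15-acetoxy-8-{[(2Z)-2-methylbut-2-enoyl]oxy}-3,10-epoxy-1-oxogermacra-2,4,11(13)-trien-12,6-olide (CNP0122132.1) | C=C1C(=O)O[C@@H]2/C=C(/COC(C)=O)C3=CC(=O)[C@@](C)(C[C@H](OC(=O)/C(C)=C\C)[C@@H]12)O3 | target

## Step count and least certain steps

Total: 15 steps. Longest linear sequence: 11 steps (steps 1–4, 8, 9, 11–15, from 1 to 25).

Step 13 (key step, proposed new method). The enolate may fail to reach the C3 carbonyl for conformational reasons. It may instead be drained by proton exchange with the vinylogous C6–H, by attack at C12, by elimination of thiolate after deprotonation at C11, or by translactonisation through the liberated O8 alkoxide before it is quenched. The fallback uses known reaction types and gives up ring A. It sets out from 14 and comes back at 23.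
- The C8 hydroxyl of 14 is angeloylated under the conditions of step 14 to give the 8-O-angelate F1.
- Aqueous HF in MeCN removes the tertiary silyl ether to give the α-hydroxy ketone F2.
- Esterification of the tertiary hydroxyl with 15 (DIC, DMAP) gives the α-acyloxy ketone F3.
- LiN(SiMe3)2 followed by acid brings about the intramolecular Claisen condensation through a five-membered transition state and dehydration, giving the furanone triene F4.
- Ring-closing metathesis of F4 (second-generation Hoveyda–Grubbs catalyst, toluene, high dilution) closes C4=C5 in the nine-membered oxacycle and delivers 23.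

Step 8. Open transition states of the allylzinc reagent could erode the facial selectivity at C7 or the anti selectivity at C8. The fallback sets out from 12 and comes back at 13. Borylation of 12 with bis(pinacolato)diboron and Pd2(dba)3 gives the allylboronate F5. Heating F5 with 6 in toluene should enforce the closed chair transition state of an allylboration, and oxidative work-up gives 13.

Step 12. Initiation at the hindered internal propenyl group next to the lactone oxygen may be slow, which opens the way to oligomerisation or double-bond migration. The fallback sets out from 14 and comes back at 17. Ethenolysis of 14 (second-generation Hoveyda–Grubbs catalyst, ethene) exchanges the propenyl for a terminal vinyl group and gives the vinyl lactone F6. Esterification with 15 as in step 11 gives the acrylate F7, whose metathesis starts at a monosubstituted alkene and closes ring A to 17.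

Step 7. The allylic bromide may shorten catalyst life, and partial ring closure through the propenyl group would erode the configurational purity at C6. The fallback sets out from 8 and comes back at 13. Steglich esterification of 8 with 15 gives the triene acetate F8. Ring-closing metathesis gives the acetoxymethyl butenolide F9. F9 is used directly as the pro-nucleophile in a palladium/indium umpolung allylation of 6 (Pd(PPh3)4 catalyst, InI, THF), which gives 13.

## Further compounds

F1 | step 13 | (4R,5R)-4-[(1S,3R)-3-{[tert-butyl(dimethyl)silyl]oxy}-3-methyl-1-{[(2Z)-2-methylbut-2-enoyl]oxy}-4-oxopentyl]-3-[(phenylsulfanyl)methyl]-5-[(1E)-prop-1-en-1-yl]oxolan-2-one | C(Sc1ccccc1)C1C(=O)O[C@H](/C=C/C)[C@H]1[C@@H](OC(=O)/C(C)=C\C)C[C@@](C)(O[Si](C)(C)C(C)(C)C)C(C)=O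
F2 | step 13 | (4R,5R)-4-[(1S,3R)-3-hydroxy-3-methyl-1-{[(2Z)-2-methylbut-2-enoyl]oxy}-4-oxopentyl]-3-[(phenylsulfanyl)methyl]-5-[(1E)-prop-1-en-1-yl]oxolan-2-one | C(Sc1ccccc1)C1C(=O)O[C@H](/C=C/C)[C@H]1[C@@H](OC(=O)/C(C)=C\C)C[C@@](C)(O)C(C)=O
F3 | step 13 | 10-O-[2-(acetoxymethyl)acryloyl] ester of F2 (α-acyloxy ketone) | C(Sc1ccccc1)C1C(=O)O[C@H](/C=C/C)[C@H]1[C@@H](OC(=O)/C(C)=C\C)C[C@@](C)(OC(=O)C(=C)COC(C)=O)C(C)=O
F4 | step 13 | (6R,7R,8S,10R)-configured open-chain furanone: 5-[3-acetoxyprop-1-en-2-yl]-2-methyl-3(2H)-furanone carrying at C10 the CH2–CH(O-angeloyl) link to the propenyl γ-lactone | C(Sc1ccccc1)C1C(=O)O[C@H](/C=C/C)[C@H]1[C@@H](OC(=O)/C(C)=C\C)C[C@@]2(C)OC(C(=C)COC(C)=O)=CC2=O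
F5 | step 8 | (5R)-5-[(1E)-prop-1-en-1-yl]-3-[(4,4,5,5-tetramethyl-1,3,2-dioxaborolan-2-yl)methyl]furan-2(5H)-one | O=C1O[C@H](/C=C/C)C=C1CB1OC(C)(C)C(C)(C)O1
F6 | step 12 | (4R,5R)-4-[(1S,3R)-3-{[tert-butyl(dimethyl)silyl]oxy}-1-hydroxy-3-methyl-4-oxopentyl]-5-ethenyl-3-[(phenylsulfanyl)methyl]oxolan-2-one | C(Sc1ccccc1)C1C(=O)O[C@H](C=C)[C@H]1[C@@H](O)C[C@@](C)(O[Si](C)(C)C(C)(C)C)C(C)=O
F7 | step 12 | 2-[(acetyloxy)methyl]prop-2-enoate of F6 at the C8 hydroxyl | C(Sc1ccccc1)C1C(=O)O[C@H](C=C)[C@H]1[C@@H](OC(=O)C(=C)COC(C)=O)C[C@@](C)(O[Si](C)(C)C(C)(C)C)C(C)=O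
F8 | step 7 | (3S,4E)-hexa-1,4-dien-3-yl 2-[(acetyloxy)methyl]prop-2-enoate | C=C(COC(C)=O)C(=O)O[C@@H](C=C)/C=C/C
F9 | step 7 | [(5R)-2-oxo-5-[(1E)-prop-1-en-1-yl]-2,5-dihydrofuran-3-yl]methyl acetate | O=C1O[C@H](/C=C/C)C=C1COC(C)=O
A1 | alternative 1 | methyl (2Z,4S)-2-(bromomethyl)-4-{[tert-butyl(dimethyl)silyl]oxy}-5-[(2R)-5-[(2Z)-3-acetoxymethyl-4-oxobut-2-en-2-yl... drawn as: (Z)-enal at C6, furanone C1–C3/C10, (Z)-allyl bromide C7=C11–C13] (bromo-enal for Barbier macrocyclisation) | C[C@]1(C[C@H](O[Si](C)(C)C(C)(C)C)/C=C(\CBr)C(=O)OC)OC(=CC1=O)/C(COC(C)=O)=C\C=O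
A2 | alternative 2 | (6R,7R,8S,10R)-configured metathesis precursor: 6-vinyl α-methylene-γ-lactone, 8-O-angelate, furanone bearing the 3-acetoxyprop-1-en-2-yl group at C3 | C=C1C(=O)O[C@H](C=C)[C@H]1[C@@H](OC(=O)/C(C)=C\C)C[C@@]2(C)OC(C(=C)COC(C)=O)=CC2=O
A3 | alternative 3 | cis-2,6-disubstituted 3,6-dihydro-2H-pyran: 2-(3-diazo-2-oxobutyl), 3-(acetoxymethyl), 5-[tert-butyl(dimethyl)silyl]oxy, 6-ethenyl (O bonded to C3 and C7) | O1[C@H](CC(=O)C(C)=[N+]=[N-])C(COC(C)=O)=C[C@@H](O[Si](C)(C)C(C)(C)C)[C@@H]1C=C
A4 | alternative 3 | ring-expanded 11-oxabicyclo[6.2.1]undecadienone with the new alkene at C7=C8 (geometry not defined), C10 quaternary, C6 silyl ether | C[C@@]12CC=C[C@H](O[Si](C)(C)C(C)(C)C)/C=C(/COC(C)=O)[C@@H](CC1=O)O2
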